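**Retrosynthetic overview**
1. Ring labels: A is the methoxy ring, B the para-linked ring, C the phenol ring, D the meta-linked ring. The plan rests on ring C: its free OH is para to the CH2CH2 bridge and the oxygen leading to ring D sits on the adjacent ring carbon. This ortho-aryloxy-para-alkylphenol pattern arises when one phenol is oxidised and a second phenol oxygen adds next to its OH.
2. Disconnection 1 (last skeletal bond, only ring): the ring C carbon–O(ring D) bond. It opens to a seco bis-bibenzyl diphenol carrying bromine on every free ortho/para carbon of rings C and D, and hydrogenolysis removes the bromines afterwards.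
3. Disconnection 2: both CH2CH2 bridges are Wittig alkenes, reduced together with loss of two benzyl ethers in one hydrogenation.
4. Disconnection 3: the A–O–B ether is an SNAr bond from the isovanillin oxygen to 4-fluorobenzaldehyde. It is made only after ring D has been attached to the isovanillin aldehyde, so two formyl groups never coexist.
5. Ring order: the four benzene rings are bought, and the 19-membered macrocycle is the only ring made, in step 8.

Key step: step 8

Assumption: both Wittig products are E/Z mixtures, drawn without alkene geometry and carried on unseparated, because step 6 erases the geometry. The target has no stereocentre.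

**Step 1**
Reactants: 1 3-(benzyloxy)benzyl alcohol
Product: 2 [3-(benzyloxy)benzyl]triphenylphosphonium bromide
Conditions: PPh3·HBr, MeCN, reflux
Reagents that add atoms: triphenylphosphine hydrobromide, [Br-].[PH+](c1ccccc1)(c1ccccc1)c1ccccc1
Why: PPh3 displaces the protonated benzylic hydroxyl and gives the Wittig salt directly (phosphonium salt formation from a benzylic alcohol), and the aryl benzyl ether is inert to this weakly acidic reagent.

**Step 2**
Reactants: 2 [3-(benzyloxy)benzyl]triphenylphosphonium bromide; 3 isovanillin (3-hydroxy-4-methoxybenzaldehyde)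
Product: 5 stilbene phenol 5-{2-[3-(benzyloxy)phenyl]ethenyl}-2-methoxyphenol (E/Z mixture), via ring D benzylidenephosphorane 4 (not isolated)
Conditions: KOtBu (2.3 equiv), THF, 0 °C to rt
Reagents that add atoms: none
Why: Wittig olefination, in which one equivalent of base holds the isovanillin OH as a phenoxide that is meta to the formyl group and so does not deactivate it, and the semi-stabilised ylide 4 then joins ring D to ring A.

**Step 3**
Reactants: 5 stilbene phenol; 6 4-fluorobenzaldehyde
Product: 7 4-(5-{2-[3-(benzyloxy)phenyl]ethenyl}-2-methoxyphenoxy)benzaldehyde (E/Z mixture)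
Conditions: K2CO3, DMF, 120 °C
Reagents that add atoms: none
Why: Nucleophilic aromatic substitution (SNAr), in which the para-formyl group activates fluoride for displacement by the only free phenoxide of 5 and leaves a single aldehyde on ring B for the next olefination.

**Step 4**
Reactants: 8 4-(benzyloxy)benzyl alcohol
Product: 9 [4-(benzyloxy)benzyl]triphenylphosphonium bromide
Conditions: PPh3·HBr, MeCN, reflux
Reagents that add atoms: triphenylphosphine hydrobromide, [Br-].[PH+](c1ccccc1)(c1ccccc1)c1ccccc1
Why: The same phosphonium salt formation as in step 1, made easier here by the para-alkoxy group, which stabilises the benzylic cation.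

**Step 5**
Reactants: 7 ring B aldehyde; 9 [4-(benzyloxy)benzyl]triphenylphosphonium bromide
Product: 11 bis-stilbene dibenzyl ether 4-{2-[3-(benzyloxy)phenyl]ethenyl}-2-(4-{2-[4-(benzyloxy)phenyl]ethenyl}phenoxy)-1-methoxybenzene (E/Z mixtures), via ring C benzylidenephosphorane 10 (not isolated)
Conditions: KOtBu (1.1 equiv), THF, 0 °C to rt
Reagents that add atoms: none
Why: Wittig olefination of the single aldehyde of 7 with an electron-rich benzylic ylide attaches ring C to ring B, and no other group in 7 reacts with the ylide.

**Step 6**
Reactants: 11 bis-stilbene dibenzyl ether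
Product: 12 seco diphenol 3-[2-(3-{4-[2-(4-hydroxyphenyl)ethyl]phenoxy}-4-methoxyphenyl)ethyl]phenol
Conditions: H2 (1 atm), 10% Pd/C, THF–MeOH, rt
Reagents that add atoms: none
Why: Heterogeneous catalytic hydrogenation saturates both stilbene alkenes and hydrogenolyses both aryl benzyl ethers in one operation, while the methyl ether and the diaryl ether are inert.

**Step 7**
Reactants: 12 seco diphenol
Product: 13 pentabromo seco diphenol 2,4,6-tribromo-3-[2-(3-{4-[2-(3,5-dibromo-4-hydroxyphenyl)ethyl]phenoxy}-4-methoxyphenyl)ethyl]phenol
Conditions: Br2 (5.0 equiv, slow addition), NaOAc, AcOH–CH2Cl2, 0 °C to rt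
Reagents that add atoms: bromine, BrBr
Why: Electrophilic aromatic bromination, in which free phenols react much faster than aryl ethers in buffered acetic acid, so the two open ortho carbons of ring C and the three ortho/para carbons of ring D (activated by both OH and alkyl) should consume the five equivalents before ring A or B reacts.

**Step 8**
Reactants: 13 pentabromo seco diphenol
Product: 16 tetrabromo macrocycle (ring C phenol free), via macrocyclic bromo dienone 14 (not isolated), via macrocyclic methoxy dienone 15 (not isolated)
Conditions: Tl(NO3)3·3H2O (1.5 equiv), MeOH–THF, 1 mM, −20 to 0 °C; filter, concentrate; Zn dust, AcOH–THF, rt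
Reagents that add atoms: none
Why: The ring C phenol binds to trivalent thallium through oxygen and gives up two electrons, leaving monovalent thallium and a phenoxenium ion whose charge sits on the two equivalent C–Br ortho carbons and on the alkyl-bearing para carbon, and the ring D phenol oxygen adds to one of the ortho carbons to give bromo dienone 14. In methanol 14 loses bromide and takes up methanol at the para carbon to give quinol ether 15, and zinc in acetic acid then delivers two electrons to whichever dienone is present, expelling bromide or methoxide and restoring the arene as 16 with the new aryloxy group next to the free OH. The closest known reaction type is this same thallium trinitrate oxidation of ortho,ortho'-dihalophenols followed by zinc reduction, which is established for macrocyclic diaryl ethers of the isodityrosine family. The 19-membered ring closes end to end by intramolecular attack of the terminal ring D oxygen on the terminal ring C cation, untemplated and favoured only by high dilution. No stereocentre is set, because the sp3 carbon of 14 and 15 forms as a racemate and is flattened again in the reduction. The step needs ring C to be the oxidised partner and ring D the nucleophile, which is secured by ring C having two bromines and its alkyl group on a charge-bearing carbon while ring D has three bromines and its alkyl group meta to oxygen, and it needs O- rather than C-attack, which is secured by bromine on every ortho and para carbon of ring D; rings A and B have no OH to bind thallium and stay out.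

**Step 9**
Reactants: 16 tetrabromo macrocycle
Product: 17 target CNP0132125.0
Conditions: H2 (1 atm), 10% Pd/C, NaOAc, MeOH–THF, rt
Reagents that add atoms: none
Why: Catalytic hydrodehalogenation of aryl bromides, with acetate as acid scavenger, cleaves all four C–Br bonds and leaves the two diaryl ethers, the methyl ether, the phenol and the saturated bridges untouched.

**Compound list**
1 | 3-(benzyloxy)benzyl alcohol | OCc1cccc(OCc2ccccc2)c1 | starting material
2 | [3-(benzyloxy)benzyl]triphenylphosphonium bromide | [Br-].c1ccc(cc1)COc1cccc(C[P+](c2ccccc2)(c2ccccc2)c2ccccc2)c1 | intermediate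
3 | isovanillin | COc1ccc(C=O)cc1O | starting material
4 | ring D benzylidenephosphorane (ylide of 2, not isolated) | c1ccc(cc1)COc1cccc(C=P(c2ccccc2)(c2ccccc2)c2ccccc2)c1 | intermediate
5 | 5-{2-[3-(benzyloxy)phenyl]ethenyl}-2-methoxyphenol, E/Z mixture | COc1ccc(C=Cc2cccc(OCc3ccccc3)c2)cc1O | intermediate
6 | 4-fluorobenzaldehyde | O=Cc1ccc(F)cc1 | starting material
7 | 4-(5-{2-[3-(benzyloxy)phenyl]ethenyl}-2-methoxyphenoxy)benzaldehyde, E/Z mixture | COc1ccc(C=Cc2cccc(OCc3ccccc3)c2)cc1Oc1ccc(C=O)cc1 | intermediate
8 | 4-(benzyloxy)benzyl alcohol | OCc1ccc(OCc2ccccc2)cc1 | starting material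
9 | [4-(benzyloxy)benzyl]triphenylphosphonium bromide | [Br-].c1ccc(cc1)COc1ccc(C[P+](c2ccccc2)(c2ccccc2)c2ccccc2)cc1 | intermediate
10 | ring C benzylidenephosphorane (ylide of 9, not isolated) | c1ccc(cc1)COc1ccc(C=P(c2ccccc2)(c2ccccc2)c2ccccc2)cc1 | intermediate
11 | bis-stilbene dibenzyl ether, E/Z mixtures | COc1ccc(C=Cc2cccc(OCc3ccccc3)c2)cc1Oc1ccc(C=Cc2ccc(OCc3ccccc3)cc2)cc1 | intermediate
12 | seco diphenol (rings D–A–O–B–C, OH on rings C and D) | COc1ccc(CCc2cccc(O)c2)cc1Oc1ccc(CCc2ccc(O)cc2)cc1 | intermediate
13 | pentabromo seco diphenol (ring C 3,5-dibromo-4-hydroxyphenyl, ring D 2,4,6-tribromo-3-hydroxyphenyl) | COc1ccc(CCc2c(Br)cc(Br)c(O)c2Br)cc1Oc1ccc(CCc2cc(Br)c(O)c(Br)c2)cc1 | intermediate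
14 | macrocyclic 6-aryloxy-2,6-dibromocyclohexa-2,4-dienone (ring C oxidised, racemic, not isolated) | COc1ccc2cc1Oc1ccc(cc1)CCC1=CC(Br)(Oc3c(Br)cc(Br)c(c3Br)CC2)C(=O)C(Br)=C1 | intermediate
15 | macrocyclic 2-aryloxy-6-bromo-4-methoxycyclohexa-2,5-dienone (ring C quinol methyl ether, racemic, not isolated) | COc1ccc2cc1Oc1ccc(cc1)CCC1(OC)C=C(Oc3c(Br)cc(Br)c(c3Br)CC2)C(=O)C(Br)=C1 | intermediate
16 | tetrabromo macrocycle (target skeleton, one Br on ring C ortho to OH, three Br on ring D ortho, ortho and para to the ether oxygen) | COc1ccc2cc1Oc1ccc(cc1)CCc1cc(Br)c(O)c(c1)Oc1c(Br)cc(Br)c(c1Br)CC2 | intermediate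
17 | CNP0132125.0, macrocyclic bis-bibenzyl diether (OMe on ring A, OH on ring C) | COc1ccc2cc1Oc1ccc(cc1)CCc1ccc(O)c(c1)Oc1cccc(c1)CC2 | target

**Step count**
Total steps: 9. Longest linear sequence: 8 (steps 1, 2, 3, 5, 6, 7, 8, 9).

**Steps most likely to fail**

**Step 8.**
- Intermolecular coupling to oligomers may outrun the end-to-end closure.
- Methanol may capture the ring C cation before the ring D oxygen arrives. This only lowers conversion, since zinc returns 13.
- Oxidation may start on ring D and reverse the direction of coupling.
- The ring D bromine between oxygen and chain must end up pointing into the macrocycle. Ring D therefore has to tilt out of the mean plane, which may slow the closure.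

The fallback sets out from 7 and comes back at 17. It makes the ring C–O–ring D ether first, intermolecularly, by copper catalysis. It then closes the macrocycle at the ring B–ring C bridge by an intramolecular Wittig reaction, a standard closure for macrocyclic bis-bibenzyls.
- Aldehyde 7 is masked with ethylene glycol (p-TsOH, toluene, Dean–Stark) as the dioxolane F1.
- H2, Pd/C in EtOAc with a trace of Et3N saturates the alkene and frees the ring D oxygen to give the bibenzyl phenol F2.
- Ullmann coupling with commercial 4-(benzyloxy)-3-bromobenzaldehyde (CuI, N,N-dimethylglycine, Cs2CO3, dioxane, 100 °C) gives the ring C aldehyde F3.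
- NaBH4 in MeOH–THF gives the benzylic alcohol F4.
- PPh3·HBr in refluxing MeCN forms the phosphonium salt, while the water released opens the dioxolane, giving the formyl phosphonium bromide F5.
- Slow addition to NaOMe in CH2Cl2 at high dilution forms the formyl ylide F6, which closes to the macrocyclic stilbene benzyl ether F7.
- H2, Pd/C then saturates the alkene and removes the benzyl group to give 17.

**Step 7.** The ring A carbon para to the diaryl ether oxygen may compete for bromine before the crowded ring D carbon between OH and chain is filled. The bromine would then be spread unevenly over the rings. Ipso attack at the alkyl-bearing carbon of ring C may also consume reagent.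

The fallback sets out from 12 and comes back at 17. It gives up selectivity and brominates ring A on purpose.
- Br2 (6.5 equiv) in AcOH–CH2Cl2 at rt should drive 12 to the single hexabromo seco diphenol F8. The sixth bromine sits on ring A para to the ether oxygen, where it also makes ring A harder to oxidise.
- The Tl(NO3)3·3H2O then Zn sequence of step 8 passes through the hexabromo-series bromo dienone F9 and the hexabromo-series methoxy dienone F10 to the pentabromo macrocycle F11.
- The hydrogenolysis of step 9 strips all five bromines to give 17.

**Step 2.** The potassium phenoxide of isovanillin may precipitate from THF, and proton transfer from unreacted phenol may quench the ylide, so the olefination may stall.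

The fallback sets out from 3 and comes back at 7. It forms the ether first and keeps the second aldehyde latent as a nitrile.
- Compound 3 and 4-fluorobenzonitrile (K2CO3, DMF, 120 °C, SNAr) give the formyl nitrile F12.
- Ylide 4, made from 2 with KOtBu in THF, converts its only aldehyde to the stilbene nitrile F13.
- i-Bu2AlH in toluene at −78 °C followed by aqueous acid passes through the aldimine F14 and gives 7.

**Further compounds**
F1 | step 8 | dioxolane acetal of 7 | COc1ccc(C=Cc2cccc(OCc3ccccc3)c2)cc1Oc1ccc(cc1)C1OCCO1
F2 | step 8 | bibenzyl phenol with ring B dioxolane | COc1ccc(CCc2cccc(O)c2)cc1Oc1ccc(cc1)C1OCCO1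
F3 | step 8 | ring C aldehyde (C–O–D ether made, ring C OBn, ring B dioxolane) | COc1ccc(CCc2cccc(Oc3cc(C=O)ccc3OCc3ccccc3)c2)cc1Oc1ccc(cc1)C1OCCO1
F4 | step 8 | ring C benzylic alcohol | COc1ccc(CCc2cccc(Oc3cc(CO)ccc3OCc3ccccc3)c2)cc1Oc1ccc(cc1)C1OCCO1
F5 | step 8 | formyl phosphonium bromide | [Br-].COc1ccc(CCc2cccc(Oc3cc(C[P+](c4ccccc4)(c4ccccc4)c4ccccc4)ccc3OCc3ccccc3)c2)cc1Oc1ccc(C=O)cc1
F6 | step 8 | formyl ylide | COc1ccc(CCc2cccc(Oc3cc(C=P(c4ccccc4)(c4ccccc4)c4ccccc4)ccc3OCc3ccccc3)c2)cc1Oc1ccc(C=O)cc1
F7 | step 8 | macrocyclic stilbene benzyl ether, E/Z mixture | COc1ccc2cc1Oc1ccc(cc1)C=Cc1ccc(OCc3ccccc3)c(c1)Oc1cccc(c1)CC2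
F8 | step 7 | hexabromo seco diphenol | COc1cc(Br)c(CCc2c(Br)cc(Br)c(O)c2Br)cc1Oc1ccc(CCc2cc(Br)c(O)c(Br)c2)cc1
F9 | step 7 | hexabromo-series bromo dienone (racemic) | COc1cc(Br)c2cc1Oc1ccc(cc1)CCC1=CC(Br)(Oc3c(Br)cc(Br)c(c3Br)CC2)C(=O)C(Br)=C1
F10 | step 7 | hexabromo-series methoxy dienone (racemic) | COc1cc(Br)c2cc1Oc1ccc(cc1)CCC1(OC)C=C(Oc3c(Br)cc(Br)c(c3Br)CC2)C(=O)C(Br)=C1
F11 | step 7 | pentabromo macrocycle | COc1cc(Br)c2cc1Oc1ccc(cc1)CCc1cc(Br)c(O)c(c1)Oc1c(Br)cc(Br)c(c1Br)CC2
F12 | step 2 | 4-(5-formyl-2-methoxyphenoxy)benzonitrile | COc1ccc(C=O)cc1Oc1ccc(C#N)cc1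
F13 | step 2 | stilbene nitrile, E/Z mixture | COc1ccc(C=Cc2cccc(OCc3ccccc3)c2)cc1Oc1ccc(C#N)cc1
F14 | step 2 | aldimine, E/Z mixture at the stilbene | COc1ccc(C=Cc2cccc(OCc3ccccc3)c2)cc1Oc1ccc(C=N)cc1
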